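**Plan**

- Retrosynthetic cuts, in order: the acyl–N bond of a chiral oxazolidinone imide (masked acid), the alkyne–vinyl bond of the enyne (Sonogashira), the ketal C6–OMe bond, a helper ester on C5, and finally the dioxane bonds C4–C5, C3–O2 and C6–O1 in one three-component event.
- Enabling feature: the 1,2-dioxane is a closed γ-hydroperoxy ketone (ketal carbon C6 lies 1,4 to the peroxy-bearing C3). C5 can be doubly activated as the central carbon of a β-keto ester, C4=C3 is the terminal alkene of a but-3-enoyl unit, and O1–O2 is dioxygen.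
- Forward: the β-keto ester, the butenoyl imide and air build the dioxane ring first (step 3). The ester helper is then removed, the ketal is fixed with methanol, the dienyl iodide is joined by Sonogashira coupling, and the auxiliary is hydrolysed last.
- Stereochemistry: the ketal carbon is set under thermodynamic control (axial OMe by the anomeric effect, both carbon chains equatorial) relative to C3. C3 forms without facial control, and its absolute configuration is secured by separating the two oxazolidinone diastereomers after ketalisation. The E-alkene comes from a Takai olefination.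

Key step: step 3

Remark: ring positions follow the target in all intermediates (O1, O2, C3 = CH carrying the CH2CO arm, C4, C5, C6 = ketal carbon). It is assumed that the two C3-epimeric series, which the radical step cannot distinguish, separate as oxazolidinone diastereomers once the ketal is fixed.

**Step 1**
Reactants: 1 hex-5-ynoic acid and 2 mono-tert-butyl malonate
Product: 4 tert-butyl 3-oxooct-7-ynoate, via acyl imidazole 3 (not isolated)
Conditions: CDI, THF, 23 °C; then 2, MgCl2, Et3N, THF, 23 → 45 °C; aq. citric acid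
Reagents that add atoms: none
Why: Activation of the acid as its acyl imidazole, C-acylation of the magnesium enolate of the malonate half ester and loss of CO2 (decarboxylative Claisen-type condensation) should give the β-keto ester under near-neutral conditions that spare the terminal alkyne, placing the ester helper on the future ring carbon C5.

**Step 2**
Reactants: 5 but-3-enoic acid and 6 (S)-4-benzyloxazolidin-2-one
Product: 8 (S)-4-benzyl-3-(but-3-enoyl)oxazolidin-2-one, via mixed pivalic anhydride 7 (not isolated)
Conditions: t-BuCOCl, Et3N, THF, −20 °C; then 6, n-BuLi, THF, −78 → 0 °C; aq. NH4Cl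
Reagents that add atoms: none
Why: N-Acylation of the lithiated oxazolidinone by the mixed anhydride at its less hindered butenoyl carbonyl should give the imide at low temperature without migration of the β,γ-double bond into conjugation, the auxiliary stereocentre being carried in unchanged from 6.

**Step 3**
Reactants: 4 tert-butyl 3-oxooct-7-ynoate and 8 (S)-4-benzyl-3-(but-3-enoyl)oxazolidin-2-one
Product: 10 tert-butyl 6-{2-[(S)-4-benzyl-2-oxooxazolidin-3-yl]-2-oxoethyl}-3-hydroxy-3-(pent-4-yn-1-yl)-1,2-dioxane-4-carboxylate (stereoisomer mixture), via open-chain hydroperoxide 9 (not isolated)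
Conditions: Mn(OAc)3·2H2O (0.2 equiv), 8 (3 equiv), AcOH, dry air (1 atm), 23 °C
Reagents that add atoms: dioxygen, O=O
Why: Trivalent manganese forms the enolate of 4 and oxidises it to the electrophilic 1,3-dicarbonyl radical at C5, which adds to the terminal CH2 of 8 (C4–C5 bond); the secondary radical at C3 then captures dioxygen (C3–O2 bond), and the peroxyl radical is reduced by divalent manganese, which regenerates the catalyst and gives hydroperoxide 9. The closest known reaction type is the manganese-acetate-catalysed aerobic [2+2+2] peroxidation of β-keto esters with alkenes to 1,2-dioxan-3-ols. The dioxane ring closes by 6-exo-trig addition of the terminal hydroperoxide oxygen to the C6 ketone (hemiketal, O1–C6). C3 is created by dioxygen capture of an acyclic radical with no facial control, so both configurations should form and are sorted as auxiliary diastereomers after step 5, while the stereocentres at C5 and C6 are transient (C5 loses its substituent in step 4, C6 is reset in step 5). The step needs the C5 radical to add to the alkene faster than it is trapped by dioxygen or cyclises onto its own alkyne, which the persistence of the doubly stabilised radical, the excess of 8 and air in place of pure oxygen should secure; regiochemistry is fixed by the single doubly activated CH2 of 4 and by addition to the unsubstituted alkene terminus.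

**Step 4**
Reactants: 10 tert-butyl 6-{2-[(S)-4-benzyl-2-oxooxazolidin-3-yl]-2-oxoethyl}-3-hydroxy-3-(pent-4-yn-1-yl)-1,2-dioxane-4-carboxylate
Product: 12 (S)-4-benzyl-3-{2-[6-hydroxy-6-(pent-4-yn-1-yl)-1,2-dioxan-3-yl]acetyl}oxazolidin-2-one (both C3 configurations), via dioxanol carboxylic acid 11 (not isolated)
Conditions: TFA/CH2Cl2 (1:4), 0 → 23 °C; evaporate; toluene, 45 °C
Reagents that add atoms: none
Why: Acidolysis of the tert-butyl ester (loss of 2-methylpropene) unmasks acid 11, whose ring-opened γ-hydroperoxy β-keto acid tautomer should decarboxylate on gentle warming and re-close to the hemiketal, removing the helper from C5 without touching the O–O bond, the imide or the alkyne.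

**Step 5**
Reactants: 12 (S)-4-benzyl-3-{2-[6-hydroxy-6-(pent-4-yn-1-yl)-1,2-dioxan-3-yl]acetyl}oxazolidin-2-one
Product: 13 (S)-4-benzyl-3-{2-[(3S,6R)-6-methoxy-6-(pent-4-yn-1-yl)-1,2-dioxan-3-yl]acetyl}oxazolidin-2-one
Conditions: MeOH, CSA (0.1 equiv), 23 °C; SiO2 chromatography
Reagents that add atoms: methanol, CO
Why: Acid-catalysed ketalisation of the peroxy hemiketal through the cyclic peroxycarbenium ion under thermodynamic control should place OMe axial (anomeric effect) and the pentynyl chain equatorial, trans to the equatorial C3 arm, and the (3S,6R) and (3R,6S) ring series, diastereomeric through the auxiliary, are then separated by chromatography to fix the absolute configuration.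

**Step 6**
Reactants: 14 dec-9-enal
Product: 15 (E)-1-iodoundeca-1,10-diene
Conditions: CrCl2, CHI3, THF/1,4-dioxane (1:6), 0 → 23 °C
Reagents that add atoms: iodoform, IC(I)I
Why: Takai olefination, in which the geminal dichromium species from iodoform and divalent chromium adds to the aldehyde and eliminates to the (E)-vinyl iodide, should leave the isolated terminal alkene untouched.

**Step 7**
Reactants: 13 (S)-4-benzyl-3-{2-[(3S,6R)-6-methoxy-6-(pent-4-yn-1-yl)-1,2-dioxan-3-yl]acetyl}oxazolidin-2-one and 15 (E)-1-iodoundeca-1,10-diene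
Product: 16 (S)-4-benzyl-3-{2-[(3S,6R)-6-[(6E)-hexadeca-6,15-dien-4-yn-1-yl]-6-methoxy-1,2-dioxan-3-yl]acetyl}oxazolidin-2-one
Conditions: PdCl2(PPh3)2 (5 mol %), CuI (10 mol %), Et3N, THF, degassed, 23 °C
Reagents that add atoms: none
Why: Sonogashira coupling of the terminal alkyne with the vinyl iodide proceeds with retention of the E geometry at ambient temperature, under which dialkyl peroxyketals are known to tolerate zerovalent palladium and monovalent copper, and the non-nucleophilic amine should not open the imide or the peroxide.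

**Step 8**
Reactants: 16 (S)-4-benzyl-3-{2-[(3S,6R)-6-[(6E)-hexadeca-6,15-dien-4-yn-1-yl]-6-methoxy-1,2-dioxan-3-yl]acetyl}oxazolidin-2-one
Product: 18 2-[(3S,6R)-6-[(6E)-hexadeca-6,15-dien-4-yn-1-yl]-6-methoxy-1,2-dioxan-3-yl]acetic acid, via peroxy acid 17 (not isolated)
Conditions: LiOH·H2O, 30% H2O2, THF/H2O (3:1), 0 °C; aq. Na2SO3; 1 M HCl to pH 4, 0 °C
Reagents that add atoms: hydrogen peroxide, OO
Why: Hydroperoxide-mediated imide hydrolysis, in which lithium hydroperoxide attacks the exocyclic carbonyl and the peroxy acid salt is reduced by sulfite, should release the acid in a cold, weakly basic medium that leaves the peroxyketal, the C3 stereocentre (no retro-Michael ring opening) and the enyne intact.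

**Compound list**

1 | hex-5-ynoic acid | C#CCCCC(=O)O | starting material
2 | mono-tert-butyl malonate (3-tert-butoxy-3-oxopropanoic acid) | CC(C)(C)OC(=O)CC(=O)O | starting material
3 | 1-(imidazol-1-yl)hex-5-yn-1-one (acyl imidazole) | C#CCCCC(=O)n1ccnc1 | intermediate
4 | tert-butyl 3-oxooct-7-ynoate | C#CCCCC(=O)CC(=O)OC(C)(C)C | intermediate
5 | but-3-enoic acid | C=CCC(=O)O | starting material
6 | (S)-4-benzyloxazolidin-2-one | O=C1N[C@@H](Cc2ccccc2)CO1 | starting material
7 | but-3-enoic pivalic anhydride | C=CCC(=O)OC(=O)C(C)(C)C | intermediate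
8 | (S)-4-benzyl-3-(but-3-enoyl)oxazolidin-2-one | C=CCC(=O)N1C(=O)OC[C@@H]1Cc1ccccc1 | intermediate
9 | tert-butyl 2-{4-[(S)-4-benzyl-2-oxooxazolidin-3-yl]-2-hydroperoxy-4-oxobutyl}-3-oxooct-7-ynoate (stereoisomer mixture) | C#CCCCC(=O)C(CC(OO)CC(=O)N1C(=O)OC[C@@H]1Cc1ccccc1)C(=O)OC(C)(C)C | intermediate
10 | tert-butyl 6-{2-[(S)-4-benzyl-2-oxooxazolidin-3-yl]-2-oxoethyl}-3-hydroxy-3-(pent-4-yn-1-yl)-1,2-dioxane-4-carboxylate (stereoisomer mixture at the ring carbons) | C#CCCCC1(O)OOC(CC(=O)N2C(=O)OC[C@@H]2Cc2ccccc2)CC1C(=O)OC(C)(C)C | intermediate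
11 | 6-{2-[(S)-4-benzyl-2-oxooxazolidin-3-yl]-2-oxoethyl}-3-hydroxy-3-(pent-4-yn-1-yl)-1,2-dioxane-4-carboxylic acid (stereoisomer mixture) | C#CCCCC1(O)OOC(CC(=O)N2C(=O)OC[C@@H]2Cc2ccccc2)CC1C(=O)O | intermediate
12 | (S)-4-benzyl-3-{2-[6-hydroxy-6-(pent-4-yn-1-yl)-1,2-dioxan-3-yl]acetyl}oxazolidin-2-one (both C3 configurations, hemiketal anomers) | C#CCCCC1(O)CCC(CC(=O)N2C(=O)OC[C@@H]2Cc2ccccc2)OO1 | intermediate
13 | (S)-4-benzyl-3-{2-[(3S,6R)-6-methoxy-6-(pent-4-yn-1-yl)-1,2-dioxan-3-yl]acetyl}oxazolidin-2-one | C#CCCC[C@]1(OC)CC[C@@H](CC(=O)N2C(=O)OC[C@@H]2Cc2ccccc2)OO1 | intermediate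
14 | dec-9-enal | C=CCCCCCCCC=O | starting material
15 | (E)-1-iodoundeca-1,10-diene | C=CCCCCCCC/C=C/I | intermediate
16 | (S)-4-benzyl-3-{2-[(3S,6R)-6-[(6E)-hexadeca-6,15-dien-4-yn-1-yl]-6-methoxy-1,2-dioxan-3-yl]acetyl}oxazolidin-2-one | C=CCCCCCCC/C=C/C#CCCC[C@]1(OC)CC[C@@H](CC(=O)N2C(=O)OC[C@@H]2Cc2ccccc2)OO1 | intermediate
17 | 2-[(3S,6R)-6-[(6E)-hexadeca-6,15-dien-4-yn-1-yl]-6-methoxy-1,2-dioxan-3-yl]ethaneperoxoic acid (lithium salt in the flask) | C=CCCCCCCC/C=C/C#CCCC[C@]1(OC)CC[C@@H](CC(=O)OO)OO1 | intermediate
18 | 2-[(3S,6R)-6-[(6E)-hexadeca-6,15-dien-4-yn-1-yl]-6-methoxy-1,2-dioxan-3-yl]acetic acid | C=CCCCCCCC/C=C/C#CCCC[C@]1(OC)CC[C@@H](CC(=O)O)OO1 | target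

**Step count:** 8 steps in total. The longest linear sequence is 6 steps (steps 1, 3, 4, 5, 7, 8).

**Steps most likely to fail**

Step 3. The C5 radical may be trapped by dioxygen, or cyclise onto its own alkyne, before it adds to the unactivated terminal alkene, and the absence of facial control at C3 halves the useful material. Fallback, a known stepwise peroxidation: setting out from 4, the sodium enolate (NaH, THF, 0 °C) is C-alkylated with (S)-4-benzyl-3-[(E)-4-bromobut-2-enoyl]oxazolidin-2-one F1 (from 6, n-BuLi and (E)-4-bromobut-2-enoyl chloride) to give keto ester F2. TFA followed by warming removes the tert-butyl ester through β-keto acid F3 and leaves keto enoyl imide F4. Urea–hydrogen peroxide with catalytic Sc(OTf)3 in MeOH converts the ketone into methoxy hydroperoxy ketal F5, and Et2NH in CF3CH2OH closes the ring by intramolecular peroxy-Michael addition. The stereoisomer mixture is equilibrated at the ketal carbon (CSA, MeOH) and chromatographed, which comes back to the route at 13.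

Step 4. Acid and heat may decompose the peroxy hemiketal faster than CO2 is lost, or the decarboxylation may stall because the acid rests as the closed hemiketal. Fallback, the helper is unmasked before any peroxide exists: setting out from 4, TFA/CH2Cl2 at 0 °C gives 3-oxooct-7-ynoic acid F6, which is used cold in place of 4 under the conditions of step 3. The hemiketal acid 11 formed in the acetic acid medium should then lose CO2 at 23 °C without added acid or heating, and the route is rejoined at 12.

Step 5. The thermodynamic bias at the ketal carbon may be incomplete, the imide may suffer acid methanolysis, and the two diastereomers, whose stereocentres are remote from the auxiliary, may not separate. Fallback, classical resolution of the acid: setting out from 12, ketalisation as in step 5 is followed, without separation, by LiOH/H2O2 hydrolysis to racemic trans-2-[6-methoxy-6-(pent-4-yn-1-yl)-1,2-dioxan-3-yl]acetic acid F7. Fractional crystallisation with a single enantiomer of 1-phenylethylamine gives the less soluble salt F8 (a trial run settles which amine enantiomer crystallises with the (3S,6R) acid), and acidification frees 2-[(3S,6R)-6-methoxy-6-(pent-4-yn-1-yl)-1,2-dioxan-3-yl]acetic acid F9. Sonogashira coupling of F9 with 15 under the conditions of step 7 comes back to the route at 18.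

**Further compounds**

F1 | step 3 | (S)-4-benzyl-3-[(E)-4-bromobut-2-enoyl]oxazolidin-2-one | BrC/C=C/C(=O)N1C(=O)OC[C@@H]1Cc1ccccc1
F2 | step 3 | tert-butyl (E)-6-[(S)-4-benzyl-2-oxooxazolidin-3-yl]-2-(hex-5-ynoyl)-6-oxohex-4-enoate | C#CCCCC(=O)C(C/C=C/C(=O)N1C(=O)OC[C@@H]1Cc1ccccc1)C(=O)OC(C)(C)C
F3 | step 3 | (E)-6-[(S)-4-benzyl-2-oxooxazolidin-3-yl]-2-(hex-5-ynoyl)-6-oxohex-4-enoic acid | C#CCCCC(=O)C(C/C=C/C(=O)N1C(=O)OC[C@@H]1Cc1ccccc1)C(=O)O
F4 | step 3 | (S)-4-benzyl-3-[(E)-6-oxoundec-2-en-10-ynoyl]oxazolidin-2-one | C#CCCCC(=O)CC/C=C/C(=O)N1C(=O)OC[C@@H]1Cc1ccccc1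
F5 | step 3 | (S)-4-benzyl-3-[(E)-6-hydroperoxy-6-methoxyundec-2-en-10-ynoyl]oxazolidin-2-one | C#CCCCC(OC)(OO)CC/C=C/C(=O)N1C(=O)OC[C@@H]1Cc1ccccc1
F6 | step 4 | 3-oxooct-7-ynoic acid | C#CCCCC(=O)CC(=O)O
F7 | step 5 | racemic trans-2-[6-methoxy-6-(pent-4-yn-1-yl)-1,2-dioxan-3-yl]acetic acid | C#CCCC[C@]1(OC)CC[C@@H](CC(=O)O)OO1.C#CCCC[C@@]1(OC)CC[C@H](CC(=O)O)OO1
F8 | step 5 | 1-phenylethylammonium 2-[(3S,6R)-6-methoxy-6-(pent-4-yn-1-yl)-1,2-dioxan-3-yl]acetate (hand of the amine not drawn) | C#CCCC[C@]1(OC)CC[C@@H](CC(=O)[O-])OO1.CC([NH3+])c1ccccc1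
F9 | step 5 | 2-[(3S,6R)-6-methoxy-6-(pent-4-yn-1-yl)-1,2-dioxan-3-yl]acetic acid | C#CCCC[C@]1(OC)CC[C@@H](CC(=O)O)OO1
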